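**Plan**
- Retrosynthesis (chain numbered from the OCH2 carbon C1'): the C5'=C6' alkene is cut first, then the two C–O bonds of the oxirane (C2'–O and C3'–O), then the aryl ether bond O7–C1', and last the C3'–CH3 and C2'–C1' bonds.
- Forward: a C7 dienol is made from pent-1-en-4-yne and joined to O7 of the intact coumarin isofraxidin. The oxirane, the only ring made, is then closed on the aryl dienyl ether, and cross-metathesis with 2-methylbut-3-en-2-ol completes the chain.
- Enabling feature: the only stereocentres, C2' and C3', are the two carbons of one trisubstituted oxirane whose aryloxymethyl group on C2' is trans to the C4' chain on C3'. This is the pattern left by oxygen transfer to an E-trisubstituted C2'=C3' alkene.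
- Stereochemistry: the E-C2'=C3' geometry comes from syn methylalumination, C2' and C3' (both R) from the dioxirane of the D-fructose-derived ketone, and the E-C5'=C6' alkene from the metathesis.

Key step: step 3

Assumption: the D-fructose-derived ketone is taken to follow its usual spiro transition-state model with this allylic aryl ether, which maps the E-alkene onto the (2R,3R) oxirane.

**Step 1**
Reactants: 1 pent-1-en-4-yne
Product: 4 (2E)-3-methylhexa-2,5-dien-1-ol, via alkenyldimethylalane 2 (not isolated), via lithium alkenylaluminate 3 (not isolated)
Conditions: Me3Al (2 equiv), Cp2ZrCl2 (0.25 equiv), CH2Cl2, 0 °C to rt; evaporate, hexane; n-BuLi, hexane/THF, −78 to 0 °C; (CH2O)n, 0 °C to rt; cold 1 M HCl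
Reagents that add atoms: trimethylaluminium, C[Al](C)C; paraformaldehyde (as formaldehyde), C=O
Why: Zirconium-catalysed methylalumination of a terminal alkyne (Negishi carboalumination) adds CH3 and Al syn with CH3 on the internal carbon, which fixes the E geometry, the butyl ate complex of the alkenylalane then adds to formaldehyde with retention, and the monosubstituted alkene is not carbometalated by Me3Al/Cp2ZrCl2.

**Step 2**
Reactants: 4 (2E)-3-methylhexa-2,5-dien-1-ol; 5 isofraxidin (7-hydroxy-6,8-dimethoxy-2H-chromen-2-one)
Product: 6 6,8-dimethoxy-7-{[(2E)-3-methylhexa-2,5-dien-1-yl]oxy}-2H-chromen-2-one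
Conditions: PPh3, DIAD, THF, 0 °C to rt
Reagents that add atoms: none
Why: Mitsunobu etherification of an acidic 7-hydroxycoumarin with a primary allylic alcohol should proceed by SN2 displacement at C1' of the alkoxyphosphonium ion, leaving the E-alkene and the skipped diene untouched.

**Step 3**
Reactants: 6 6,8-dimethoxy-7-{[(2E)-3-methylhexa-2,5-dien-1-yl]oxy}-2H-chromen-2-one
Product: 7 6,8-dimethoxy-7-{[(2R,3R)-3-methyl-3-(prop-2-en-1-yl)oxiran-2-yl]methoxy}-2H-chromen-2-one
Conditions: 1,2:4,5-di-O-isopropylidene-β-D-erythro-2,3-hexodiulo-2,6-pyranose (0.3 equiv), KHSO5 (as 2KHSO5·KHSO4·K2SO4, 1.4 equiv), K2CO3, Bu4NHSO4 (cat.), MeCN/CH2(OMe)2/aq. Na2B4O7 buffer (pH 10.5), −10 to 0 °C; aq. NaH2PO4 work-up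
Reagents that add atoms: potassium peroxymonosulfate (KHSO5), [K+].[O-]S(=O)(=O)OO
Why: KHSO5 adds to the carbonyl group of the ketone catalyst and the adduct closes to a chiral dioxirane, which hands one oxygen atom to the C2'=C3' π bond in a concerted, stereospecific step through a spiro transition state and returns the ketone; this is the Shi epoxidation of an E-trisubstituted alkene, a well-established substrate class. The oxirane, the only ring formed, closes by this single [2+1] oxygen-atom transfer that makes the C2'–O and C3'–O bonds together, so the E geometry of 6 is copied into the trans relationship of the C1' and C4' substituents. Both stereocentres, C2' and C3', are set by the catalyst: in the spiro transition state the alkene hydrogen on C2' lies next to the fused dioxolane of the D-fructose-derived ketone, which should expose the face leading to the (2R,3R) oxirane, the same sense in which this ketone converts trans-β-methylstyrene and 1-phenylcyclohexene into their (R,R) oxides. The step needs site selectivity among three alkenes and enantioface selectivity: the electrophilic dioxirane should prefer the trisubstituted, most electron-rich C2'=C3' bond over the monosubstituted C5'=C6' vinyl group and the electron-poor, lactone-conjugated coumarin C3=C4 bond, and the oxidant is kept near one equivalent to hold that preference. The carbonate buffer suppresses Baeyer–Villiger loss of the catalyst and acid opening of the product, and any lactone that opens to the (Z)-coumarinate should reclose on the mildly acidic work-up.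

**Step 4**
Reactants: 7 6,8-dimethoxy-7-{[(2R,3R)-3-methyl-3-(prop-2-en-1-yl)oxiran-2-yl]methoxy}-2H-chromen-2-one; 8 2-methylbut-3-en-2-ol
Product: 9 7-({(2R,3R)-3-[(2E)-4-hydroxy-4-methylpent-2-en-1-yl]-3-methyloxiran-2-yl}methoxy)-6,8-dimethoxy-2H-chromen-2-one
Conditions: 8 (5 equiv), second-generation Grubbs catalyst (H2IMes)(PCy3)Cl2Ru=CHPh (5 mol %), CH2Cl2, 40 °C
Reagents that add atoms: none
Why: Olefin cross-metathesis between a readily dimerising monosubstituted alkene and a slowly dimerising tertiary allylic alcohol should favour the cross product and, being reversible, settle on the E-alkene, while the coumarin C3=C4 bond, the oxirane and the C2'/C3' stereocentres are not engaged.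

**Compound list**
1 | pent-1-en-4-yne | C=CCC#C | starting material
2 | dimethyl[(1E)-2-methylpenta-1,4-dien-1-yl]alane | C[Al](C)/C=C(\C)CC=C | intermediate
3 | lithium butyl(dimethyl)[(1E)-2-methylpenta-1,4-dien-1-yl]aluminate | [Li+].CCCC[Al-](C)(C)/C=C(\C)CC=C | intermediate
4 | (2E)-3-methylhexa-2,5-dien-1-ol | OC/C=C(\C)CC=C | intermediate
5 | isofraxidin (7-hydroxy-6,8-dimethoxy-2H-chromen-2-one) | COc1cc2ccc(=O)oc2c(OC)c1O | starting material
6 | 6,8-dimethoxy-7-{[(2E)-3-methylhexa-2,5-dien-1-yl]oxy}-2H-chromen-2-one | COc1cc2ccc(=O)oc2c(OC)c1OC/C=C(\C)CC=C | intermediate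
7 | 6,8-dimethoxy-7-{[(2R,3R)-3-methyl-3-(prop-2-en-1-yl)oxiran-2-yl]methoxy}-2H-chromen-2-one | COc1cc2ccc(=O)oc2c(OC)c1OC[C@H]1O[C@]1(C)CC=C | intermediate
8 | 2-methylbut-3-en-2-ol | C=CC(C)(C)O | starting material
9 | 7-({(2R,3R)-3-[(2E)-4-hydroxy-4-methylpent-2-en-1-yl]-3-methyloxiran-2-yl}methoxy)-6,8-dimethoxy-2H-chromen-2-one | COc1cc2ccc(=O)oc2c(OC)c1OC[C@H]1O[C@]1(C)C/C=C/C(C)(C)O | target

**Step count**
Total steps: 4. Longest linear sequence: 4 steps (1 → 4 → 6 → 7 → 9).

**Steps most likely to fail**

Step 3 (epoxidation). What may go wrong: insufficient enantioface discrimination for an allylic ether carrying a large aryloxy group, partial oxidation of the vinyl group, or hydrolytic opening of the lactone in the basic buffer that lowers recovery. Fallback: the oxirane is made before the ether bond, by titanium–tartrate epoxidation directed by the free allylic hydroxyl group. Setting out from 4, Sharpless asymmetric epoxidation (Ti(OiPr)4, D-(−)-diethyl tartrate, t-BuOOH, 4 Å molecular sieves, CH2Cl2, −20 °C) should give [(2R,3R)-3-methyl-3-(prop-2-en-1-yl)oxiran-2-yl]methanol F1. The hydroxyl group confines oxygen delivery to the allylic alkene, and the D-tartrate selects the face opposite to the one the L-tartrate uses for geraniol. Mitsunobu coupling of F1 with isofraxidin 5 (PPh3, DIAD, THF) then comes back to the route at 7.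

Step 1 (methylalumination and hydroxymethylation). What may go wrong: loss of the low-boiling enyne and dienol on handling, competing metalation of the acetylenic C–H or of the doubly activated CH2 group, or incomplete capture of the alkenyl–aluminium bond by formaldehyde. Fallback: a hydroalumination, iodination and methylation sequence in which the methyl group is introduced last. Setting out from 1, deprotonation with EtMgBr in THF and addition to paraformaldehyde should give hex-5-en-2-yn-1-ol F2. Hydroxyl-directed anti hydroalumination with NaAlH2(OCH2CH2OCH3)2 in THF, followed by I2 at −78 °C, should give (2Z)-3-iodohexa-2,5-dien-1-ol F3. Excess Me2CuLi in Et2O at 0 °C replaces iodine by methyl with retention of geometry and comes back to the route at 4.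

Step 4 (cross-metathesis). What may go wrong: self-metathesis of 7 outrunning the cross reaction with the hindered tertiary allylic alcohol, migration of the C5'=C6' alkene through ruthenium hydride species, opening of the oxirane by ruthenium residues, or erosion of the E/Z purity at the last stage. Fallback: the metathesis is moved to the simple dienol and a hydroxyl-directed epoxidation then chooses the alkene. Setting out from 4, cross-metathesis with 8 (second-generation Grubbs catalyst (H2IMes)(PCy3)Cl2Ru=CHPh, CH2Cl2, 40 °C) should give (2E,5E)-3,7-dimethylocta-2,5-diene-1,7-diol F4. Sharpless asymmetric epoxidation (Ti(OiPr)4, D-(−)-diethyl tartrate, t-BuOOH, CH2Cl2, −20 °C) should give [(2R,3R)-3-[(2E)-4-hydroxy-4-methylpent-2-en-1-yl]-3-methyloxiran-2-yl]methanol F5, because the primary allylic alcohol directs the reagent to C2=C3 while the alkene next to the tertiary alcohol reacts far more slowly in this system. Mitsunobu coupling of F5 with isofraxidin 5 at the primary hydroxyl group (PPh3, DIAD, THF) comes back to the route at 9.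

**Further compounds**
F1 | step 3 | [(2R,3R)-3-methyl-3-(prop-2-en-1-yl)oxiran-2-yl]methanol | OC[C@H]1O[C@]1(C)CC=C
F2 | step 1 | hex-5-en-2-yn-1-ol | OCC#CCC=C
F3 | step 1 | (2Z)-3-iodohexa-2,5-dien-1-ol | OC/C=C(\I)CC=C
F4 | step 4 | (2E,5E)-3,7-dimethylocta-2,5-diene-1,7-diol | OC/C=C(\C)C/C=C/C(C)(C)O
F5 | step 4 | [(2R,3R)-3-[(2E)-4-hydroxy-4-methylpent-2-en-1-yl]-3-methyloxiran-2-yl]methanol | OC[C@H]1O[C@]1(C)C/C=C/C(C)(C)O
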